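**Retrosynthetic overview**
1. Target 13 ⇐ dithionite reduction of macrocyclic aryloxyquinone 12 ⇐ ring-closing C–O bond formation: the ring A phenoxide displaces bromide from bromoquinone 11. The 21-membered macrocycle is the only ring formed, and it is formed last.
2. 11 ⇐ selective oxidation of the hydroquinone ring of 10 ⇐ global O-demethylation of 9.
3. 9 ⇐ two copper-catalysed aryl-Grignard/alkyl-bromide couplings on 1,14-dibromotetradecane, ring B (from 3) first and ring A (from 7) second.
4. 3 ⇐ 4-methoxyphenol by ortho,ortho-dibromination and O-methylation. The two bromines flank the oxygen that ends as the ring B hydroxyl between chain and ether: one carries the chain, the other is the leaving group of the key step.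

Assumption: the target has no stereogenic element (it is achiral), so no stereocentre has to be set; 4-methoxyphenol, 1,14-dibromotetradecane and 1-bromo-3,5-dimethoxybenzene are taken as catalogue chemicals.

**Step 1**
Reactants: 1 4-methoxyphenol
Product: 2 2,6-dibromo-4-methoxyphenol
Conditions: Br2 (2.05 equiv), CH2Cl2, 0 °C → rt
Reagents that add atoms: bromine, BrBr
Why: Electrophilic aromatic bromination; the free hydroxyl is the strongest activator and its para position is blocked by methoxy, so both bromines enter ortho to OH, the 2,6-pattern ring B needs.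

**Step 2**
Reactants: 2 2,6-dibromo-4-methoxyphenol
Product: 3 1,3-dibromo-2,5-dimethoxybenzene
Conditions: MeI, K2CO3, DMF, 40 °C
Reagents that add atoms: iodomethane, CI
Why: Williamson ether synthesis; the acidic 2,6-dibromophenol is fully ionised by K2CO3 and methylated on oxygen, masking it for the organometallic steps.

**Step 3**
Reactants: 3 1,3-dibromo-2,5-dimethoxybenzene; 4 1,14-dibromotetradecane
Product: 6 1-bromo-3-(14-bromotetradecyl)-2,5-dimethoxybenzene, via arylmagnesium chloride 5 (not isolated)
Conditions: i-PrMgCl·LiCl (1.05 equiv), THF, 0 °C → rt; then 4 (3 equiv), Li2CuCl4 (5 mol%), −20 °C → rt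
Reagents that add atoms: none
Why: Bromine–magnesium exchange (turbo-Grignard), helped by the ortho-methoxy group and stopping after one exchange because the arylmagnesium is electron-rich, then a copper-catalysed Kochi-type sp2–sp3 coupling in which the threefold excess of 4 keeps double arylation low and the second aryl bromide is untouched.

**Step 4**
Reactants: 6 1-bromo-3-(14-bromotetradecyl)-2,5-dimethoxybenzene; 7 1-bromo-3,5-dimethoxybenzene
Product: 9 1-bromo-3-[14-(3,5-dimethoxyphenyl)tetradecyl]-2,5-dimethoxybenzene, via 3,5-dimethoxyphenylmagnesium bromide 8 (not isolated)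
Conditions: 7 (1.6 equiv), Mg, THF, reflux; then 6, Li2CuCl4 (3 mol%), THF/NMP, 0 °C → rt
Reagents that add atoms: none
Why: Grignard formation and copper-catalysed Tamura–Kochi coupling; the cuprate attacks only the primary alkyl bromide, so the aryl bromide of ring B survives for the key step.

**Step 5**
Reactants: 9 1-bromo-3-[14-(3,5-dimethoxyphenyl)tetradecyl]-2,5-dimethoxybenzene
Product: 10 2-bromo-6-[14-(3,5-dihydroxyphenyl)tetradecyl]benzene-1,4-diol
Conditions: BBr3 (8 equiv), CH2Cl2, −78 °C → rt; MeOH, then degassed H2O
Reagents that add atoms: none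
Why: Lewis-acid aryl methyl ether cleavage with BBr3 (O–B bond formation, then SN2 loss of MeBr) frees all four phenols while the aryl bromide and the alkyl chain are inert.

**Step 6**
Reactants: 10 2-bromo-6-[14-(3,5-dihydroxyphenyl)tetradecyl]benzene-1,4-diol
Product: 13 target macrocycle 1²,1⁵,3⁵-trihydroxy-2-oxa-1,3(1,3)-dibenzenacycloheptadecaphane, via bromoquinone 11 (not isolated), via macrocyclic aryloxyquinone 12 (not isolated)
Conditions: Ag2O (1.2 equiv), MgSO4, THF, rt, filter under Ar; dilute to 1 mM in MeCN, Cs2CO3 (2.5 equiv), rt, dark; then aq. Na2S2O4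
Reagents that add atoms: none
Why: Proposed new method: a redox-switched macrocyclic substitution; the electron-rich bromohydroquinone of 10 is inert to phenoxides, but two-electron oxidation (Ag2O oxidises the hydroquinone and leaves the resorcinol alone) makes bromoquinone 11, a vinylogous acyl bromide, whose bromine-bearing carbon is attacked through oxygen by the caesium phenoxide of ring A. Irreversible loss of bromide (addition–elimination) fixes the ether at the ipso carbon, whereas oxa-Michael addition at the C–H carbons is reversible in aprotic medium; 1 mM dilution favours the strain-free 21-membered ring, and dithionite returns quinone 12 to the hydroquinone. The closest known reaction type is the intermolecular displacement of halide from halo-1,4-quinones by phenoxides, which has not been used as a ring-closing step or coupled to an oxidation–reduction switch on a free polyphenol.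

**Compound list**
1 | 4-methoxyphenol | COc1ccc(O)cc1 | starting material
2 | 2,6-dibromo-4-methoxyphenol | COc1cc(Br)c(O)c(Br)c1 | intermediate
3 | 1,3-dibromo-2,5-dimethoxybenzene | COc1cc(Br)c(OC)c(Br)c1 | intermediate
4 | 1,14-dibromotetradecane | BrCCCCCCCCCCCCCCBr | starting material
5 | (3-bromo-2,5-dimethoxyphenyl)magnesium chloride (LiCl complex, formed in situ) | COc1cc(Br)c(OC)c([Mg]Cl)c1 | intermediate
6 | 1-bromo-3-(14-bromotetradecyl)-2,5-dimethoxybenzene | COc1cc(Br)c(OC)c(CCCCCCCCCCCCCCBr)c1 | intermediate
7 | 1-bromo-3,5-dimethoxybenzene | COc1cc(Br)cc(OC)c1 | starting material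
8 | 3,5-dimethoxyphenylmagnesium bromide (formed in situ) | COc1cc(OC)cc([Mg]Br)c1 | intermediate
9 | 1-bromo-3-[14-(3,5-dimethoxyphenyl)tetradecyl]-2,5-dimethoxybenzene | COc1cc(Br)c(OC)c(CCCCCCCCCCCCCCc2cc(OC)cc(OC)c2)c1 | intermediate
10 | 2-bromo-6-[14-(3,5-dihydroxyphenyl)tetradecyl]benzene-1,4-diol | Oc1cc(Br)c(O)c(CCCCCCCCCCCCCCc2cc(O)cc(O)c2)c1 | intermediate
11 | 2-bromo-6-[14-(3,5-dihydroxyphenyl)tetradecyl]cyclohexa-2,5-diene-1,4-dione (bromoquinone, formed in situ) | O=C1C=C(Br)C(=O)C(CCCCCCCCCCCCCCc2cc(O)cc(O)c2)=C1 | intermediate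
12 | macrocyclic aryloxyquinone, the 1,4-benzoquinone form of 13 (ring B = 2-alkyl-6-aryloxy-1,4-benzoquinone; ring A = 3-hydroxy-5-oxyphenyl; (CH2)14 bridge; formed in situ) | Oc1cc2cc(c1)OC1=CC(=O)C=C(C1=O)CCCCCCCCCCCCCC2 | intermediate
13 | CNP0393720, 1²,1⁵,3⁵-trihydroxy-2-oxa-1,3(1,3)-dibenzenacycloheptadecaphane: ring A is a 5-alkylresorcinol whose second oxygen is bonded to C6 of ring B, a 2-alkylhydroquinone; a (CH2)14 chain joins the rings; achiral | Oc1cc2cc(c1)Oc1cc(O)cc(c1O)CCCCCCCCCCCCCC2 | target

**Totals**
Total steps: 6. Longest linear sequence: 6 (1 → 2 → 3 → 6 → 9 → 10 → 13).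

**Steps most likely to fail**

Step 6 (the proposed new step). The risks are C- instead of O-attack by the resorcinolate, attack at the C–H carbon next to the bromine, and oligomers. The fallback is a known copper-catalysed Ullmann macro-etherification on the protected hydroquinone; it sets out from 6 and comes back to the route at 13. Bromide 6 is coupled (Li2CuCl4 cat., THF) with [3,5-bis(benzyloxy)phenyl]magnesium bromide F1, made from catalogue 1-bromo-3,5-bis(benzyloxy)benzene and Mg, to give 1-bromo-3-{14-[3,5-bis(benzyloxy)phenyl]tetradecyl}-2,5-dimethoxybenzene F2. BCl3 with pentamethylbenzene (CH2Cl2, −78 °C) removes only the benzyl groups and gives 5-[14-(3-bromo-2,5-dimethoxyphenyl)tetradecyl]benzene-1,3-diol F3. CuI, N,N-dimethylglycine, Cs2CO3, dioxane, 100 °C at 2 mM closes the ring to the macrocyclic diaryl ether dimethyl ether F4 (13 with both ring B hydroxyls methylated), and BBr3 then gives 13.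

Step 3. The risks are incomplete or double bromine–magnesium exchange and double arylation of 4. The fallback reverses the polarity and uses a palladium-catalysed Negishi coupling; it sets out from 4 and comes back at 9, replacing steps 3 and 4. Grignard reagent 8 is coupled with excess 4 (Li2CuCl4 cat.) to give 1-(14-bromotetradecyl)-3,5-dimethoxybenzene F5. Zinc dust and LiCl (THF, 50 °C) convert it into [14-(3,5-dimethoxyphenyl)tetradecyl]zinc bromide F6, which is coupled with 3 (3 equiv, excess recovered) under Pd(OAc)2/SPhos to give 9.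

Step 4. The risks are bromine–magnesium scrambling between excess 8 and the aryl bromide of 6, and homocoupling. The fallback replaces the Grignard by a chemoselective Negishi coupling; it sets out from 6 and comes back at 9. Zinc dust and LiCl insert only into the alkyl bromide of 6 to give [14-(3-bromo-2,5-dimethoxyphenyl)tetradecyl]zinc bromide F7. Coupling with catalogue 1-iodo-3,5-dimethoxybenzene under Pd(PPh3)4 (THF, rt), where the C–I bond reacts before the electron-rich C–Br bond, gives 9.

**Further compounds**
F1 | step 6 | [3,5-bis(benzyloxy)phenyl]magnesium bromide | Br[Mg]c1cc(OCc2ccccc2)cc(OCc2ccccc2)c1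
F2 | step 6 | 1-bromo-3-{14-[3,5-bis(benzyloxy)phenyl]tetradecyl}-2,5-dimethoxybenzene | COc1cc(Br)c(OC)c(CCCCCCCCCCCCCCc2cc(OCc3ccccc3)cc(OCc3ccccc3)c2)c1
F3 | step 6 | 5-[14-(3-bromo-2,5-dimethoxyphenyl)tetradecyl]benzene-1,3-diol | COc1cc(Br)c(OC)c(CCCCCCCCCCCCCCc2cc(O)cc(O)c2)c1
F4 | step 6 | macrocyclic diaryl ether dimethyl ether (13 with both ring B hydroxyls as methyl ethers) | Oc1cc2cc(c1)Oc1cc(OC)cc(c1OC)CCCCCCCCCCCCCC2
F5 | step 3 | 1-(14-bromotetradecyl)-3,5-dimethoxybenzene | COc1cc(CCCCCCCCCCCCCCBr)cc(OC)c1
F6 | step 3 | [14-(3,5-dimethoxyphenyl)tetradecyl]zinc bromide | COc1cc(CCCCCCCCCCCCCC[Zn]Br)cc(OC)c1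
F7 | step 4 | [14-(3-bromo-2,5-dimethoxyphenyl)tetradecyl]zinc bromide | COc1cc(Br)c(OC)c(CCCCCCCCCCCCCC[Zn]Br)c1
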